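**Retrosynthetic overview**

- Feature: in the enolised triketone ring, C5′ lies between the oxygenated carbons C4′ and C6′ and carries two methyl groups. The ring is therefore an acylphloroglucinol methylated twice at its single unsubstituted carbon, and both C5′–CH3 bonds are cut last (target ⇒ aromatic 3′-(decalinylmethyl) isovalerylphloroglucinol + 2 MeI).
- C3′–CH2 bond: reductive alkylation of isovalerylphloroglucinol (phloroglucinol + isovaleryl chloride) with the decalin C1-carbaldehyde.
- Aldehyde ⇒ C1 ketone (one-carbon homologation, formyl equatorial). The C1 oxygen comes from the C3 carbonyl by Wharton transposition. The C4 carbinol and the trans C5–H come from Birch reduction and Rubottom oxidation of ent-α-cyperone.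
- Ring order: ring B is (S)-carvone; ring A is annulated onto it (auxiliary-controlled Michael addition to ethyl vinyl ketone sets C10, aldol condensation closes C4–C5); the aromatic ring is attached intact and dearomatised only in the last step.

Key step: step 15

Remark: decalin positions follow eudesmane numbering (ring A = C1–C5 and C10, ring B = C5–C10; C10 carries the angular methyl, C5 is the ring-fusion CH, C4 the carbinol carbon, C7 the isopropenyl carbon); primed locants denote the phloroglucinol-derived ring (C1′ acyl, C3′ CH2, C5′ gem-dimethyl). Dihydrocarvone 2 is carried on as its C2-epimer mixture, since C2 becomes trigonal in step 2. The target is handled as the enol tautomer drawn in its SMILES.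

**Step 1**
Reactants: 1 (S)-(+)-carvone
Product: 2 (2S,5S)-2-methyl-5-(prop-1-en-2-yl)cyclohexan-1-one [(−)-trans-dihydrocarvone]
Conditions: L-Selectride [LiBH(s-Bu)3], THF, −78 °C; then H2O
Reagents that add atoms: none
Why: Conjugate (1,4-) hydride reduction of the α-methyl enone by a bulky trialkylborohydride should leave the isopropenyl group and the C5 stereocentre untouched, and the C2 configuration set on protonation does not matter because it is erased in step 2.

**Step 2**
Reactants: 2 (2S,5S)-dihydrocarvone; 3 (S)-(−)-1-phenylethylamine; 4 pent-1-en-3-one (ethyl vinyl ketone)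
Product: 7 (2R,5S)-2-methyl-2-(3-oxopentyl)-5-(prop-1-en-2-yl)cyclohexan-1-one, via ketimine 5 (not isolated), via Michael-adduct ketimine 6 (not isolated)
Conditions: 3, TsOH (cat.), PhMe, reflux (Dean–Stark); 4, THF, 40 °C; 10% aq. AcOH, rt
Reagents that add atoms: pent-1-en-3-one (compound 4), C=CC(=O)CC; water, O
Why: Asymmetric Michael addition of a chiral ketimine through its more substituted secondary enamine tautomer (compact aza-ene-like transition state with internal N–H transfer), in which the (S)-1-phenylethyl group should direct the oxopentyl chain to the face trans to the isopropenyl group so that the C10 methyl ends cis to it (C2 of the ketone R); this is the mirror image of the pairing that leads to natural α-cyperone.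

**Step 3**
Reactants: 7 (2R,5S)-diketone
Product: 8 (7S,10R)-eudesma-4,11-dien-3-one [(−)-α-cyperone, enantiomer of the natural ketone]
Conditions: NaOMe, MeOH, rt to 50 °C
Reagents that add atoms: none
Why: Intramolecular aldol condensation (ring-closing half of the Robinson annulation): the ethyl ketone enolises at its methylene (C4), adds to the ring carbonyl (C5) in a six-membered closure and dehydrates to the conjugated enone, without touching C7 or the quaternary C10.

**Step 4**
Reactants: 8 (−)-α-cyperone
Product: 10 (5S,7S,10R)-3-(trimethylsilyloxy)eudesma-3,11-diene, via lithium enolate 9 (not isolated)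
Conditions: Li, NH3(l)/THF, t-BuOH (1 equiv), −78 °C; isoprene; evaporate NH3; TMSCl, Et3N, THF, 0 °C
Reagents that add atoms: chlorotrimethylsilane, C[Si](C)(C)Cl
Why: Birch-type dissolving-metal reduction of the enone, in which the β-carbon C5 is protonated axially on the face opposite the C10 methyl (trans ring fusion) and the regiodefined C3–C4 enolate is trapped on oxygen as its silyl enol ether; the isolated isopropenyl alkene is not reduced.

**Step 5**
Reactants: 10 silyl enol ether
Product: 12 (4R,5S,7S,10R)-4-hydroxyeudesm-11-en-3-one (4-OH and H-5 on the face opposite to the C4 and C10 methyl groups), via α-silyloxy ketone 11 (not isolated)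
Conditions: mCPBA (1.05 equiv), NaHCO3, CH2Cl2, −20 °C; then 1 M HCl, THF, 0 °C
Reagents that add atoms: mCPBA, O=C(OO)c1cccc(Cl)c1
Why: Rubottom oxidation: the electron-rich tetrasubstituted silyl enol ether should be epoxidised far faster than the 1,1-disubstituted isopropenyl group, and the peracid approaches C4 on the face opposite the syn-axial C10 methyl, which places the hydroxyl trans to that methyl and the C4 methyl axial, as in the target.

**Step 6**
Reactants: 12 hydroxy ketone
Product: 13 (4R,5S,7S,10R)-4-hydroxyeudesma-1,11-dien-3-one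
Conditions: IBX, DMSO/PhF, 75 °C
Reagents that add atoms: none
Why: IBX-mediated α,β-dehydrogenation of a ketone that can enolise only toward C2 should give the 1-en-3-one; the tertiary alcohol cannot be oxidised and no stereocentre is involved.

**Step 7**
Reactants: 13 hydroxy enone
Product: 14 (1S,2S,4R,5S,7S,10S)-1,2-epoxy-4-hydroxyeudesm-11-en-3-one (epoxide on the face opposite the C10 methyl)
Conditions: 30% H2O2, NaOH (aq.), MeOH, 0 °C
Reagents that add atoms: hydrogen peroxide, OO
Why: Weitz–Scheffer nucleophilic epoxidation: hydroperoxide adds to C1 of the enone on the face opposite the adjacent angular methyl and closes the epoxide on that face, while the unactivated isopropenyl group is inert to the nucleophilic oxidant.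

**Step 8**
Reactants: 14 epoxy ketone
Product: 16 (1R,4S,5S,7S,10S)-eudesma-2,11-diene-1,4-diol, via epoxy hydrazone 15 (not isolated)
Conditions: N2H4·H2O, AcOH (cat.), MeOH, 0 °C to rt
Reagents that add atoms: none
Why: Wharton transposition: the C3 hydrazone opens the epoxide to a vinyl diazene that loses N2, giving the 2-ene with the C1–O bond of the epoxide retained, so the oxygen moves from C3 to C1 with the C1 configuration set in step 7.

**Step 9**
Reactants: 16 allylic diol
Product: 17 (4S,5S,7S,10S)-4-hydroxyeudesma-2,11-dien-1-one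
Conditions: Dess–Martin periodinane, NaHCO3, CH2Cl2, rt
Reagents that add atoms: none
Why: Periodinane oxidation of the secondary allylic alcohol to the enone; the tertiary C4 alcohol has no carbinol hydrogen and should survive.

**Step 10**
Reactants: 17 hydroxy enone
Product: 18 (4S,5S,7S,10S)-4-hydroxyeudesm-11-en-1-one
Conditions: [(Ph3P)CuH]6 (0.4 equiv), PhH, H2O (3 equiv), rt
Reagents that add atoms: none
Why: Copper hydride conjugate reduction is chemoselective for the enone C=C over the isolated isopropenyl alkene and proceeds through a copper enolate, so the γ-hydroxyl is not eliminated; C2 and C3 become CH2 and no stereocentre is affected.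

**Step 11**
Reactants: 18 hydroxy ketone
Product: 19 (4S,5S,7S,10S)-1-(methoxymethylidene)eudesm-11-en-4-ol (E/Z mixture)
Conditions: MeOCH2PPh3Cl, KOtBu (4 equiv each), THF, 0 to 50 °C
Reagents that add atoms: (methoxymethyl)triphenylphosphonium chloride, COC[P+](c1ccccc1)(c1ccccc1)c1ccccc1.[Cl-]
Why: Wittig olefination with the non-stabilised methoxymethylidene ylide, used in excess to cover the tertiary alkoxide, homologates the C1 ketone by one carbon; the enol ether geometry is of no consequence.

**Step 12**
Reactants: 19 enol ether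
Product: 20 (1S,4S,5S,7S,10S)-4-hydroxyeudesm-11-ene-1-carbaldehyde [(1S,4S,4aS,6S,8aS)-4-hydroxy-4,8a-dimethyl-6-(prop-1-en-2-yl)decahydronaphthalene-1-carbaldehyde; formyl equatorial and cis to the C10 methyl]
Conditions: 2 M aq. HCl, THF, 0 °C to rt; then K2CO3, MeOH, rt
Reagents that add atoms: water, O
Why: Enol ether hydrolysis protonates C1 on the face opposite the C10 methyl, and base equilibration through the enolate should settle the formyl group in the thermodynamically preferred equatorial position, which is the C1 configuration of the target.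

**Step 13**
Reactants: 21 phloroglucinol; 22 isovaleryl chloride
Product: 23 3-methyl-1-(2,4,6-trihydroxyphenyl)butan-1-one (isovalerylphloroglucinol)
Conditions: AlCl3 (3.5 equiv), PhNO2, 60 °C
Reagents that add atoms: isovaleryl chloride (compound 22), CC(C)CC(=O)Cl
Why: Friedel–Crafts acylation of the symmetrical triphenol; the first acyl group deactivates the ring, so the monoketone should be the main product.

**Step 14**
Reactants: 20 decalin aldehyde; 23 isovalerylphloroglucinol
Product: 25 1-{2,4,6-trihydroxy-3-[((1R,4S,5S,7S,10R)-4-hydroxyeudesm-11-en-1-yl)methyl]phenyl}-3-methylbutan-1-one, via o-quinone methide 24 (not isolated)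
Conditions: L-proline (20 mol %), Hantzsch ester (1.3 equiv), 23 (2 equiv), CH2Cl2/EtOH, rt to 40 °C
Reagents that add atoms: none
Why: Three-component reductive alkylation: amine-catalysed Knoevenagel-type condensation of the aldehyde at one of the two equivalent free ring carbons gives an o-quinone methide, which is reduced at its exocyclic carbon by hydride transfer from the dihydropyridine and rearomatises; C1 keeps its equatorial configuration, which is also the thermodynamic one should the aldehyde equilibrate through its enamine.

**Step 15**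
Reactants: 25 aromatic acylphloroglucinol; 26 iodomethane
Product: 28 3,5-dihydroxy-4-{[(1R,4S,5S,7S,10R)-4-hydroxyeudesm-11-en-1-yl]methyl}-6,6-dimethyl-2-(3-methylbutanoyl)cyclohexa-2,4-dien-1-one (CNP0490948.1), via mono-C-methyl phenol 27 (not isolated)
Conditions: NaOMe (4 equiv), MeI (2.2 equiv, slow addition), MeOH, 0 °C to rt; then 1 M HCl
Reagents that add atoms: iodomethane (compound 26), CI
Why: Methoxide turns the acylphloroglucinol into its ambident phenoxide, which attacks MeI in an SN2 reaction through C5′, the only ring carbon that still bears hydrogen, and tautomerises back to the aromatic 5′-methyl phenol 27; the phenoxide of 27 is methylated again at the same carbon, which now has no hydrogen to lose, so the ring stays dearomatised as a delocalised triketone enolate that resists further alkylation and gives 28 on acidification. The closest known reaction type is the base-mediated dearomative C,C-dimethylation of acylphloroglucinols to acylfilicinic acids. No ring is closed and no stereocentre is formed; the five decalin stereocentres, the tertiary alcohol and the isopropenyl group are spectators under NaOMe/MeI. The step needs C- over O-alkylation, for which the hydrogen-bonding protic medium and the soft iodide electrophile are chosen. It also needs the second methyl to enter at C5′ and not at C3′, which the β-branched decalinylmethyl group on C3′ should secure by shielding that carbon, while C5′ carries only a methyl group. Limiting MeI to about two equivalents should keep O-methyl ethers and overalkylated products minor.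

**Compound list**

1 | (S)-(+)-carvone | C=C(C)[C@H]1CC=C(C)C(=O)C1 | starting material
2 | (2S,5S)-2-methyl-5-(prop-1-en-2-yl)cyclohexan-1-one [(−)-trans-dihydrocarvone] | C=C(C)[C@H]1CC[C@H](C)C(=O)C1 | intermediate
3 | (S)-(−)-1-phenylethylamine | C[C@H](N)c1ccccc1 | starting material
4 | pent-1-en-3-one (ethyl vinyl ketone) | C=CC(=O)CC | starting material
5 | N-[(S)-1-phenylethyl] ketimine of 2 (C2 epimers, in equilibrium with its enamine) | C=C(C)[C@H]1CCC(C)C(=N[C@@H](C)c2ccccc2)C1 | intermediate
6 | N-[(S)-1-phenylethyl] ketimine of diketone 7 (ring C=N) | C=C(C)[C@H]1CC[C@](C)(CCC(=O)CC)C(=N[C@@H](C)c2ccccc2)C1 | intermediate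
7 | (2R,5S)-2-methyl-2-(3-oxopentyl)-5-(prop-1-en-2-yl)cyclohexan-1-one | C=C(C)[C@H]1CC[C@](C)(CCC(=O)CC)C(=O)C1 | intermediate
8 | (7S,10R)-eudesma-4,11-dien-3-one [(−)-α-cyperone] | C=C(C)[C@H]1CC[C@]2(C)CCC(=O)C(C)=C2C1 | intermediate
9 | lithium (5S,7S,10R)-eudesma-3,11-dien-3-olate | C=C(C)[C@H]1CC[C@]2(C)CCC([O-])=C(C)[C@H]2C1.[Li+] | intermediate
10 | (5S,7S,10R)-3-(trimethylsilyloxy)eudesma-3,11-diene | C=C(C)[C@H]1CC[C@]2(C)CCC(O[Si](C)(C)C)=C(C)[C@H]2C1 | intermediate
11 | (4R,5S,7S,10R)-4-(trimethylsilyloxy)eudesm-11-en-3-one | C=C(C)[C@H]1CC[C@]2(C)CCC(=O)[C@](C)(O[Si](C)(C)C)[C@H]2C1 | intermediate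
12 | (4R,5S,7S,10R)-4-hydroxyeudesm-11-en-3-one | C=C(C)[C@H]1CC[C@]2(C)CCC(=O)[C@](C)(O)[C@H]2C1 | intermediate
13 | (4R,5S,7S,10R)-4-hydroxyeudesma-1,11-dien-3-one | C=C(C)[C@H]1CC[C@]2(C)C=CC(=O)[C@](C)(O)[C@H]2C1 | intermediate
14 | (1S,2S,4R,5S,7S,10S)-1,2-epoxy-4-hydroxyeudesm-11-en-3-one | C=C(C)[C@H]1CC[C@]2(C)[C@@H]3O[C@@H]3C(=O)[C@](C)(O)[C@H]2C1 | intermediate
15 | hydrazone of 14 at C3 | C=C(C)[C@H]1CC[C@]2(C)[C@@H]3O[C@@H]3C(=NN)[C@](C)(O)[C@H]2C1 | intermediate
16 | (1R,4S,5S,7S,10S)-eudesma-2,11-diene-1,4-diol | C=C(C)[C@H]1CC[C@]2(C)[C@H](O)C=C[C@](C)(O)[C@H]2C1 | intermediate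
17 | (4S,5S,7S,10S)-4-hydroxyeudesma-2,11-dien-1-one | C=C(C)[C@H]1CC[C@]2(C)C(=O)C=C[C@](C)(O)[C@H]2C1 | intermediate
18 | (4S,5S,7S,10S)-4-hydroxyeudesm-11-en-1-one | C=C(C)[C@H]1CC[C@]2(C)C(=O)CC[C@](C)(O)[C@H]2C1 | intermediate
19 | (4S,5S,7S,10S)-1-(methoxymethylidene)eudesm-11-en-4-ol | C=C(C)[C@H]1CC[C@]2(C)C(=COC)CC[C@](C)(O)[C@H]2C1 | intermediate
20 | (1S,4S,5S,7S,10S)-4-hydroxyeudesm-11-ene-1-carbaldehyde | C=C(C)[C@H]1CC[C@]2(C)[C@@H](C=O)CC[C@](C)(O)[C@H]2C1 | intermediate
21 | phloroglucinol | Oc1cc(O)cc(O)c1 | starting material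
22 | isovaleryl chloride | CC(C)CC(=O)Cl | starting material
23 | 3-methyl-1-(2,4,6-trihydroxyphenyl)butan-1-one | CC(C)CC(=O)c1c(O)cc(O)cc1O | intermediate
24 | o-quinone methide from 20 and 23 | C=C(C)[C@H]1CC[C@]2(C)[C@@H](C=C3C(=O)C=C(O)C(C(=O)CC(C)C)=C3O)CC[C@](C)(O)[C@H]2C1 | intermediate
25 | 1-{2,4,6-trihydroxy-3-[((1R,4S,5S,7S,10R)-4-hydroxyeudesm-11-en-1-yl)methyl]phenyl}-3-methylbutan-1-one | C=C(C)[C@H]1CC[C@]2(C)[C@@H](Cc3c(O)cc(O)c(C(=O)CC(C)C)c3O)CC[C@](C)(O)[C@H]2C1 | intermediate
26 | iodomethane | CI | starting material
27 | 5′-methyl derivative of 25 (aromatic mono-C-methyl phenol) | C=C(C)[C@H]1CC[C@]2(C)[C@@H](Cc3c(O)c(C)c(O)c(C(=O)CC(C)C)c3O)CC[C@](C)(O)[C@H]2C1 | intermediate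
28 | 3,5-dihydroxy-4-{[(1R,4S,5S,7S,10R)-4-hydroxyeudesm-11-en-1-yl]methyl}-6,6-dimethyl-2-(3-methylbutanoyl)cyclohexa-2,4-dien-1-one (CNP0490948.1) | C=C(C)[C@H]1CC[C@]2(C)[C@@H](CC3=C(O)C(C)(C)C(=O)C(C(=O)CC(C)C)=C3O)CC[C@](C)(O)[C@H]2C1 | target

**Step count**

Total step count: 15. Longest linear sequence: 14 (steps 1–12, 14, 15); step 13 is the side branch.

**Steps most likely to fail, with fallbacks**

Step 15. Site control may be lost in the second methylation: it may go to C3′ or to oxygen, and a third methyl may follow, so that 28 forms as one component of a mixture. The fallback dearomatises before the fragments are joined. It sets out from 23: NaOMe/MeI in MeOH on this simple phenol, a known preparation of acylfilicinic acids, gives 3,5-dihydroxy-6,6-dimethyl-2-(3-methylbutanoyl)cyclohexa-2,4-dien-1-one F1, which is separated from its mono- and tetramethyl congeners. Its single remaining ring CH is then condensed with aldehyde 20 under the conditions of step 14 to the alkylidene triketone F2, which is reduced in the same flask by the Hantzsch ester. This comes back to the route at 28.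

Step 14. Condensation of the hindered α-branched aldehyde may be slow, and the o-quinone methide may tautomerise to a vinylphenol (loss of the C1 stereocentre) or the product may be alkylated a second time at C5′. The fallback makes the aryl–carbon bond by polar addition and sets out from 21 and 20. Phloroglucinol 21 with MOMCl/i-Pr2NEt gives 1,3,5-tris(methoxymethoxy)benzene F3. Ortho-lithiation (n-BuLi, THF, 0 °C) and addition to aldehyde 20 gives the benzylic carbinol F4. Ionic hydrogenation of this doubly ortho-oxygenated benzylic alcohol (Et3SiH, TFA, CH2Cl2, −78 °C) gives the arylmethyl decalin F5. A second ortho-lithiation (n-BuLi, 2.2 equiv) and acylation with N-methoxy-N-methyl-3-methylbutanamide gives the aryl ketone F6. Cleavage of the three acetals (HCl, MeOH, rt) comes back to the route at 25.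

Step 11. The basic ylide may enolise the ketone, and the adjacent quaternary C10 may block addition, so that ketone is recovered. The fallback homologates through a nitrile and sets out from 18. Reductive cyanation with TosMIC (KOtBu, DME/t-BuOH, 0 to 40 °C) gives the C1 carbonitrile F7, which the basic medium equilibrates toward the equatorial epimer. DIBAL-H (PhMe, −78 °C) followed by aqueous acid and brief K2CO3/MeOH treatment comes back to the route at 20.

**Further compounds**

F1 | step 15 | 3,5-dihydroxy-6,6-dimethyl-2-(3-methylbutanoyl)cyclohexa-2,4-dien-1-one | CC(C)CC(=O)C1=C(O)C=C(O)C(C)(C)C1=O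
F2 | step 15 | alkylidene triketone from 20 and F1 (not isolated) | C=C(C)[C@H]1CC[C@]2(C)[C@@H](C=C3C(=O)C(C)(C)C(=O)C(C(=O)CC(C)C)=C3O)CC[C@](C)(O)[C@H]2C1
F3 | step 14 | 1,3,5-tris(methoxymethoxy)benzene | COCOc1cc(OCOC)cc(OCOC)c1
F4 | step 14 | benzylic carbinol from 20 and lithiated F3 (carbinol epimers) | C=C(C)[C@H]1CC[C@]2(C)[C@@H](C(O)c3c(OCOC)cc(OCOC)cc3OCOC)CC[C@](C)(O)[C@H]2C1
F5 | step 14 | (1R,4S,5S,7S,10R)-1-[2,4,6-tris(methoxymethoxy)benzyl]eudesm-11-en-4-ol | C=C(C)[C@H]1CC[C@]2(C)[C@@H](Cc3c(OCOC)cc(OCOC)cc3OCOC)CC[C@](C)(O)[C@H]2C1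
F6 | step 14 | tris(methoxymethyl) ether of 25 | C=C(C)[C@H]1CC[C@]2(C)[C@@H](Cc3c(OCOC)cc(OCOC)c(C(=O)CC(C)C)c3OCOC)CC[C@](C)(O)[C@H]2C1
F7 | step 11 | (1S,4S,5S,7S,10R)-4-hydroxyeudesm-11-ene-1-carbonitrile | C=C(C)[C@H]1CC[C@]2(C)[C@@H](C#N)CC[C@](C)(O)[C@H]2C1
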